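## Retrosynthetic overview

1. Target 18 ⇐ 17 by removal of three MOM groups; the benzoyl group ⇐ ortho-lithiation/acylation of the aryl triether 14 (last C–C bond).
2. 14 ⇐ ester 10: the second methyl of the ring CMe2 carbon is the ester carbon of 10 (CO2Me → CH2OH → CHO → CH3).
3. 10 ⇐ α-chloro ketone 8 by Favorskii contraction: the cyclopentane (isopropenyl CH, CH2, aryl CH, quaternary C, CH2) arises from the cyclohexanone ring of 8, whose carbonyl carbon is pushed out of the ring onto the quaternary carbon.
4. 8 ⇐ (R)-carvone 3 + aryl cuprate from 2 (trans 1,4-addition, then enolate chlorination); both stereocentres of the target are fixed here, before the contraction.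
5. Enabling feature: in the cyclopentane the CMe2 carbon lies between the aryl-bearing CH and a ring CH2. Read backwards, one of its methyls is a former ring C=O flanked by a tertiary C–Cl and an enolisable CH2. Ring order: both benzene rings are bought, the six-membered ring comes with carvone, the five-membered ring is made in step 4.

Key step: step 4

## Remarks on the chemistry (assumptions)

- The target is read as the trans-(1R,4R) cyclopentane (aryl and isopropenyl on opposite faces; numbering from the aryl-bearing carbon). The isopropenyl centre maps onto C-5 of (R)-carvone with unchanged descriptor.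
- Rotation about the aryl–cyclopentyl bond is taken as free, so the two open aryl positions of 14 are equivalent.
- The configuration drawn at the chlorine-bearing carbon of 8 and at the quaternary carbon of 9–13 is the one expected from the mechanisms. This carbon becomes the non-stereogenic CMe2 carbon in 14, so its configuration has no bearing on the target.

## Route

Step 1
Reactants: 1 phloroglucinol (benzene-1,3,5-triol)
Product: 2 1,3,5-tris(methoxymethoxy)benzene
Conditions: MOMCl, i-Pr2NEt, DMF, 0 °C → rt
Reagents that add atoms: chloromethyl methyl ether (MOMCl), COCCl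
Why: Threefold O-alkylation of the phenol with a hard α-chloro ether (Williamson-type acetal formation) under amine base, which should favour O- over C-alkylation; no stereocentre is formed.

Step 2
Reactants: 2 1,3,5-tris(methoxymethoxy)benzene; 3 (R)-(−)-carvone [(5R)-2-methyl-5-(prop-1-en-2-yl)cyclohex-2-en-1-one]
Product: 6 trimethyl({(3R,5R)-2-methyl-5-(prop-1-en-2-yl)-3-[2,4,6-tris(methoxymethoxy)phenyl]cyclohex-1-en-1-yl}oxy)silane, via aryllithium 4 (not isolated), via lithium diarylcuprate 5 (not isolated)
Conditions: 2, n-BuLi, THF, 0 °C; CuI (0.5 equiv), −40 °C; then TMSCl, 3, −78 → −20 °C; Et3N, aq. NH4Cl/NH3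
Reagents that add atoms: chlorotrimethylsilane, C[Si](C)(C)Cl
Why: Directed ortho-lithiation between two OMOM groups, then TMSCl-accelerated Gilman cuprate 1,4-addition; the aryl group should enter C-3 axially, anti to the C-5 isopropenyl group as in known cuprate additions to carvone, which sets the aryl-bearing centre trans to the isopropenyl centre, and the enolate is captured regiospecifically as the silyl enol ether.

Step 3
Reactants: 6 the silyl enol ether from step 2
Product: 8 (2S,3S,5R)-2-chloro-2-methyl-5-(prop-1-en-2-yl)-3-[2,4,6-tris(methoxymethoxy)phenyl]cyclohexan-1-one, via lithium enolate 7 (not isolated)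
Conditions: MeLi, THF, 0 °C; then NCS, −78 °C; aq. NH4Cl
Reagents that add atoms: N-chlorosuccinimide, ClN1C(=O)CCC1=O
Why: Regiospecific lithium enolate formation by Si–O cleavage, then electrophilic α-chlorination at −78 °C, where the enolate should outrun the electron-rich arene and the alkene; chlorine is expected to enter axially, anti to the pseudoaxial C-3 aryl group, giving the tertiary chloride trans to the aryl group.

Step 4
Reactants: 8 the α-chloro ketone from step 3
Product: 10 methyl (1R,2S,4R)-1-methyl-4-(prop-1-en-2-yl)-2-[2,4,6-tris(methoxymethoxy)phenyl]cyclopentane-1-carboxylate, via cyclopropanone 9 (not isolated)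
Conditions: NaOMe (3 equiv), Et2O, 0 °C → rt
Reagents that add atoms: sodium methoxide, C[O-].[Na+]
Why: Favorskii rearrangement: methoxide deprotonates C-6, the only enolisable position, and the enolate displaces the axial tertiary chloride at C-2 with inversion to give the cis-fused bicyclo[3.1.0]hexan-6-one 9; methoxide then adds to the strained carbonyl and the hemiketal opens toward the less substituted (secondary) carbanion at the former C-6, which is protonated. The closest known case is the contraction of 2-chloro-2-methylcyclohexanone to methyl 1-methylcyclopentanecarboxylate. The cyclopentane is closed by the C-6→C-2 bond in a 3-exo-tet enolate alkylation, and the carbonyl carbon ends up as the ester on the new quaternary carbon. That quaternary centre is set by inversion at the C–Cl carbon (substrate control), but it is erased in step 7, while the aryl and isopropenyl centres are β to the carbonyl and cannot epimerise. The step needs regioselective cyclopropanone opening and ring closure in preference to loss of HCl or methoxide substitution; the first follows from carbanion stability. The second is secured by the chlorine being axial and aligned with the enolate π-system, by the only ring β-hydrogen (H-3) being cis to chlorine and so not anti-periplanar, and by the aprotic medium.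

Step 5
Reactants: 10 the methyl ester from step 4
Product: 11 {(1R,2R,4R)-1-methyl-4-(prop-1-en-2-yl)-2-[2,4,6-tris(methoxymethoxy)phenyl]cyclopentyl}methanol
Conditions: LiAlH4, THF, 0 °C → reflux; H2O/NaOH work-up
Reagents that add atoms: none
Why: Hydride reduction of a hindered ester to the neopentyl primary alcohol with LiAlH4; MOM ethers and the isolated alkene are inert, and no stereocentre is touched.

Step 6
Reactants: 11 the primary alcohol from step 5
Product: 12 (1R,2S,4R)-1-methyl-4-(prop-1-en-2-yl)-2-[2,4,6-tris(methoxymethoxy)phenyl]cyclopentane-1-carbaldehyde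
Conditions: TPAP (5 mol %), NMO, 4 Å MS, CH2Cl2, rt
Reagents that add atoms: none
Why: Ley–Griffith oxidation of a primary alcohol to the aldehyde under neutral conditions; the aldehyde has no α-hydrogen, so it can neither epimerise nor enolise.

Step 7
Reactants: 12 the aldehyde from step 6
Product: 14 2-[(1R,4R)-2,2-dimethyl-4-(prop-1-en-2-yl)cyclopentyl]-1,3,5-tris(methoxymethoxy)benzene, via hydrazone 13 (not isolated)
Conditions: N2H4·H2O, KOH, diethylene glycol, 130 → 200 °C, under N2
Reagents that add atoms: none
Why: Wolff–Kishner reduction of a non-enolisable aldehyde to a methyl group; the base-stable MOM acetals and the unconjugated alkene should survive (air is excluded so that no diimide reduces the alkene), and the former quaternary stereocentre becomes the CMe2 carbon.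

Step 8
Reactants: 14 the aryl triether from step 7; 15 N-methoxy-N-methylbenzamide
Product: 17 phenyl{3-[(1R,4R)-2,2-dimethyl-4-(prop-1-en-2-yl)cyclopentyl]-2,4,6-tris(methoxymethoxy)phenyl}methanone, via aryllithium 16 (not isolated)
Conditions: n-BuLi, THF, 0 °C; then 15, −78 °C → rt; aq. NH4Cl
Reagents that add atoms: none
Why: Directed ortho-metalation at either of the two equivalent ring positions flanked by two OMOM groups, then Weinreb ketone synthesis, whose chelated tetrahedral adduct should prevent over-addition; no stereocentre is affected.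

Step 9
Reactants: 17 the protected benzophenone from step 8
Product: 18 phenyl{3-[(1R,4R)-2,2-dimethyl-4-(prop-1-en-2-yl)cyclopentyl]-2,4,6-trihydroxyphenyl}methanone (target)
Conditions: 3 M aq. HCl, MeOH, rt → 40 °C
Reagents that add atoms: none
Why: Acid-catalysed methanolysis of the three aryl MOM acetals, as used for prenylated acylphloroglucinols; the trans relation of aryl and isopropenyl groups should prevent phenol-to-alkene cyclisation under these mild conditions.

## Compound list

1 | phloroglucinol (benzene-1,3,5-triol) | Oc1cc(O)cc(O)c1 | starting material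
2 | 1,3,5-tris(methoxymethoxy)benzene | COCOc1cc(OCOC)cc(OCOC)c1 | intermediate
3 | (R)-(−)-carvone, (5R)-2-methyl-5-(prop-1-en-2-yl)cyclohex-2-en-1-one | C=C(C)[C@@H]1CC=C(C)C(=O)C1 | starting material
4 | [2,4,6-tris(methoxymethoxy)phenyl]lithium | [Li]c1c(OCOC)cc(OCOC)cc1OCOC | intermediate
5 | lithium bis[2,4,6-tris(methoxymethoxy)phenyl]cuprate | [Li+].COCOc1cc(OCOC)c([Cu-]c2c(OCOC)cc(OCOC)cc2OCOC)c(OCOC)c1 | intermediate
6 | trimethyl({(3R,5R)-2-methyl-5-(prop-1-en-2-yl)-3-[2,4,6-tris(methoxymethoxy)phenyl]cyclohex-1-en-1-yl}oxy)silane | C=C(C)[C@@H]1C[C@@H](c2c(OCOC)cc(OCOC)cc2OCOC)C(C)=C(O[Si](C)(C)C)C1 | intermediate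
7 | lithium (3R,5R)-2-methyl-5-(prop-1-en-2-yl)-3-[2,4,6-tris(methoxymethoxy)phenyl]cyclohex-1-en-1-olate | C=C(C)[C@@H]1C[C@@H](c2c(OCOC)cc(OCOC)cc2OCOC)C(C)=C(O[Li])C1 | intermediate
8 | (2S,3S,5R)-2-chloro-2-methyl-5-(prop-1-en-2-yl)-3-[2,4,6-tris(methoxymethoxy)phenyl]cyclohexan-1-one | C=C(C)[C@@H]1C[C@@H](c2c(OCOC)cc(OCOC)cc2OCOC)[C@](C)(Cl)C(=O)C1 | intermediate
9 | (1S,2S,4R,5R)-1-methyl-4-(prop-1-en-2-yl)-2-[2,4,6-tris(methoxymethoxy)phenyl]bicyclo[3.1.0]hexan-6-one | C=C(C)[C@@H]1C[C@@H](c2c(OCOC)cc(OCOC)cc2OCOC)[C@]2(C)C(=O)[C@H]12 | intermediate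
10 | methyl (1R,2S,4R)-1-methyl-4-(prop-1-en-2-yl)-2-[2,4,6-tris(methoxymethoxy)phenyl]cyclopentane-1-carboxylate | C=C(C)[C@@H]1C[C@@H](c2c(OCOC)cc(OCOC)cc2OCOC)[C@](C)(C(=O)OC)C1 | intermediate
11 | {(1R,2R,4R)-1-methyl-4-(prop-1-en-2-yl)-2-[2,4,6-tris(methoxymethoxy)phenyl]cyclopentyl}methanol | C=C(C)[C@@H]1C[C@@H](c2c(OCOC)cc(OCOC)cc2OCOC)[C@](C)(CO)C1 | intermediate
12 | (1R,2S,4R)-1-methyl-4-(prop-1-en-2-yl)-2-[2,4,6-tris(methoxymethoxy)phenyl]cyclopentane-1-carbaldehyde | C=C(C)[C@@H]1C[C@@H](c2c(OCOC)cc(OCOC)cc2OCOC)[C@](C)(C=O)C1 | intermediate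
13 | (E)-hydrazone of 12, {(1R,2R,4R)-1-methyl-4-(prop-1-en-2-yl)-2-[2,4,6-tris(methoxymethoxy)phenyl]cyclopentyl}methanal hydrazone | C=C(C)[C@@H]1C[C@@H](c2c(OCOC)cc(OCOC)cc2OCOC)[C@](C)(/C=N/N)C1 | intermediate
14 | 2-[(1R,4R)-2,2-dimethyl-4-(prop-1-en-2-yl)cyclopentyl]-1,3,5-tris(methoxymethoxy)benzene | C=C(C)[C@@H]1C[C@@H](c2c(OCOC)cc(OCOC)cc2OCOC)C(C)(C)C1 | intermediate
15 | N-methoxy-N-methylbenzamide | CON(C)C(=O)c1ccccc1 | starting material
16 | {3-[(1R,4R)-2,2-dimethyl-4-(prop-1-en-2-yl)cyclopentyl]-2,4,6-tris(methoxymethoxy)phenyl}lithium | C=C(C)[C@@H]1C[C@@H](c2c(OCOC)cc(OCOC)c([Li])c2OCOC)C(C)(C)C1 | intermediate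
17 | phenyl{3-[(1R,4R)-2,2-dimethyl-4-(prop-1-en-2-yl)cyclopentyl]-2,4,6-tris(methoxymethoxy)phenyl}methanone | C=C(C)[C@@H]1C[C@@H](c2c(OCOC)cc(OCOC)c(C(=O)c3ccccc3)c2OCOC)C(C)(C)C1 | intermediate
18 | phenyl{3-[(1R,4R)-2,2-dimethyl-4-(prop-1-en-2-yl)cyclopentyl]-2,4,6-trihydroxyphenyl}methanone | C=C(C)[C@@H]1C[C@@H](c2c(O)cc(O)c(C(=O)c3ccccc3)c2O)C(C)(C)C1 | target

## Step count and risks

Total step count: 9. Longest linear sequence: 9 steps (1 → 18 through steps 1–9); carvone 3 enters at step 2 and the amide 15 at step 8.

Steps most likely to fail, riskiest first: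

**Step 4 (Favorskii contraction).** At the hindered tertiary α-chloro ketone, loss of HCl toward the exocyclic methylene ketone, or methoxide attack at the carbonyl with epoxy-ether formation, may outrun the enolate ring closure. The fallback sets out from silyl enol ether 6 and comes back at aldehyde 12, replacing steps 3–6 by a semipinacol (Meinwald-type) contraction. Compound 6 is cleaved with MeLi to lithium enolate 7, which is O-sulfonylated with N-phenyltriflimide to give (3R,5R)-2-methyl-5-(prop-1-en-2-yl)-3-[2,4,6-tris(methoxymethoxy)phenyl]cyclohex-1-en-1-yl trifluoromethanesulfonate F1. Palladium-catalysed formate reduction (Pd(OAc)2, PPh3, Bu3N, HCO2H, DMF) should give 2-[(1R,5S)-2-methyl-5-(prop-1-en-2-yl)cyclohex-2-en-1-yl]-1,3,5-tris(methoxymethoxy)benzene F2. Buffered mCPBA at 0 °C is expected to epoxidise the trisubstituted ring alkene in preference to the isopropenyl group and anti to the aryl group, giving 2-[(1S,2S,4R,6R)-1-methyl-4-(prop-1-en-2-yl)-7-oxabicyclo[4.1.0]heptan-2-yl]-1,3,5-tris(methoxymethoxy)benzene F3. A bulky aluminium Lewis acid of the kind known to favour alkyl over hydride shift in trisubstituted epoxides (methylaluminium bis(4-bromo-2,6-di-tert-butylphenoxide), CH2Cl2, −78 °C) should open the tertiary C–O bond with anti migration of the ring CH2 and deliver 12 with the same configuration as in the main route.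

**Step 2 (cuprate addition).** Transfer of the di-ortho-substituted aryl group from copper to the β-carbon of the α-methyl enone may be slow, so that 1,2-addition, enolisation or reduction of carvone take over. The fallback sets out from carvone 3 and aryllithium 4 and comes back at aldehyde 12, replacing conjugate addition by allylic substitution. Luche reduction of 3 (NaBH4, CeCl3, MeOH) should give (1R,5R)-2-methyl-5-(prop-1-en-2-yl)cyclohex-2-en-1-ol F4, which is esterified with picolinic acid (DCC, DMAP) to (1R,5R)-2-methyl-5-(prop-1-en-2-yl)cyclohex-2-en-1-yl pyridine-2-carboxylate F5. Aryllithium 4 is transmetalated with MgBr2·OEt2 to bromo[2,4,6-tris(methoxymethoxy)phenyl]magnesium F6. With CuBr·SMe2, F6 should substitute F5 in the anti-SN2′ mode, the aryl group entering the γ-carbon on the face opposite to the leaving group and therefore trans to the isopropenyl group. This gives the cyclohexene F2 of the first fallback, which is carried through epoxide F3 to 12 as described there. γ-Selectivity is essential here, because α-substitution with inversion would give the enantiomeric skeleton; the chelating picolinate is chosen for that reason.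

**Step 7 (Wolff–Kishner reduction).** Hydrazone formation at the neopentyl aldehyde beside the bulky aryl group may stall or divert to the azine, and the isopropenyl double bond may migrate in hot base. The fallback sets out from alcohol 11 and comes back at 14, avoiding the carbonyl stage and omitting step 6. MsCl/Et3N should give {(1R,2R,4R)-1-methyl-4-(prop-1-en-2-yl)-2-[2,4,6-tris(methoxymethoxy)phenyl]cyclopentyl}methyl methanesulfonate F7, and hydride displacement with LiEt3BH in refluxing THF is expected to give 14.

Further compounds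
F1 | step 4 | (3R,5R)-2-methyl-5-(prop-1-en-2-yl)-3-[2,4,6-tris(methoxymethoxy)phenyl]cyclohex-1-en-1-yl trifluoromethanesulfonate | C=C(C)[C@@H]1C[C@@H](c2c(OCOC)cc(OCOC)cc2OCOC)C(C)=C(OS(=O)(=O)C(F)(F)F)C1
F2 | step 4 | 2-[(1R,5S)-2-methyl-5-(prop-1-en-2-yl)cyclohex-2-en-1-yl]-1,3,5-tris(methoxymethoxy)benzene | C=C(C)[C@@H]1C[C@@H](c2c(OCOC)cc(OCOC)cc2OCOC)C(C)=CC1
F3 | step 4 | 2-[(1S,2S,4R,6R)-1-methyl-4-(prop-1-en-2-yl)-7-oxabicyclo[4.1.0]heptan-2-yl]-1,3,5-tris(methoxymethoxy)benzene | C=C(C)[C@@H]1C[C@@H](c2c(OCOC)cc(OCOC)cc2OCOC)[C@]2(C)O[C@@H]2C1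
F4 | step 2 | (1R,5R)-2-methyl-5-(prop-1-en-2-yl)cyclohex-2-en-1-ol [(−)-cis-carveol] | C=C(C)[C@@H]1CC=C(C)[C@H](O)C1
F5 | step 2 | (1R,5R)-2-methyl-5-(prop-1-en-2-yl)cyclohex-2-en-1-yl pyridine-2-carboxylate | C=C(C)[C@@H]1CC=C(C)[C@H](OC(=O)c2ccccn2)C1
F6 | step 2 | bromo[2,4,6-tris(methoxymethoxy)phenyl]magnesium | Br[Mg]c1c(OCOC)cc(OCOC)cc1OCOC
F7 | step 7 | {(1R,2R,4R)-1-methyl-4-(prop-1-en-2-yl)-2-[2,4,6-tris(methoxymethoxy)phenyl]cyclopentyl}methyl methanesulfonate | C=C(C)[C@@H]1C[C@@H](c2c(OCOC)cc(OCOC)cc2OCOC)[C@](C)(COS(C)(=O)=O)C1
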